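**Retrosynthetic overview**
1. The ten-membered carbocycle is formed last, by ring-closing metathesis that makes the (Z)-C1=C10 olefin from a seco-diene (vinyl at C1, isopropenyl at C10); the C3 PMB ether comes off afterwards.
2. The C8–C9 bond and the C8 carbinol come from reagent-controlled methallylboration of a lactone C8 aldehyde; the tiglate is put on before ring closure.
3. Key union: an intermolecular Evans syn-aldol (C6–C7) between imide 17 (C7, C8, C11–C13) and epoxy aldehyde 8 (C1–C6, C15); the adduct lactonises, so the γ-lactone is the second ring formed.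
4. Aldehyde 8: Wittig enal, Brown allylation (C3), Katsuki–Sharpless epoxidation (C4/C5; the oxirane is the first ring formed).
5. Imide 17: Evans alkylation (C11), then exchange of the auxiliary onto the other carboxyl.

Assumption: germacrane numbering (C1–C15) is used for locants in the comments; base-derived salts of reactants (enolates, alkoxides) and boron esters cleaved in the work-up are not given compound numbers.

**Route**

Step 1
Reactants: 1 2-[(tert-butyldimethylsilyl)oxy]acetaldehyde; 2 2-(triphenyl-λ5-phosphanylidene)propanal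
Product: 3 (2E)-4-[(tert-butyldimethylsilyl)oxy]-2-methylbut-2-enal
Conditions: PhMe, 90 °C
Reagents that add atoms: none
Why: Wittig olefination with a stabilised formyl ylide is E-selective and gives the C3–C6 enal with the C15 methyl in place.

Step 2
Reactants: 3 (2E)-4-[(tert-butyldimethylsilyl)oxy]-2-methylbut-2-enal
Product: 4 (2E,4S)-1-[(tert-butyldimethylsilyl)oxy]-3-methylhepta-2,6-dien-4-ol
Conditions: (−)-Ipc2BOMe (from (+)-α-pinene), CH2=CHCH2MgBr, Et2O, −78 °C to rt; then 3, −78 °C; 3 M NaOH, 30% H2O2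
Reagents that add atoms: allylmagnesium bromide, C=CC[Mg]Br
Why: Brown allylboration through a chair transition state; the allylborane of this pinene series gives the (S)-carbinol with α-methyl enals, which sets C3.

Step 3
Reactants: 4 (2E,4S)-1-[(tert-butyldimethylsilyl)oxy]-3-methylhepta-2,6-dien-4-ol
Product: 5 tert-butyl{[(2E,4S)-4-[(4-methoxyphenyl)methoxy]-3-methylhepta-2,6-dien-1-yl]oxy}dimethylsilane
Conditions: NaH, 4-methoxybenzyl chloride, Bu4NI (cat.), DMF, 0 °C to rt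
Reagents that add atoms: 4-methoxybenzyl chloride, COc1ccc(CCl)cc1
Why: Williamson etherification protects C3–OH as a PMB ether that can be removed at the end under neutral oxidative conditions; the E-olefin keeps the alkoxide away from the silyl ether.

Step 4
Reactants: 5 tert-butyl{[(2E,4S)-4-[(4-methoxyphenyl)methoxy]-3-methylhepta-2,6-dien-1-yl]oxy}dimethylsilane
Product: 6 (2E,4S)-4-[(4-methoxyphenyl)methoxy]-3-methylhepta-2,6-dien-1-ol
Conditions: Bu4NF, THF, 0 °C to rt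
Reagents that add atoms: none
Why: Fluoride cleaves the primary allylic silyl ether and leaves the PMB ether untouched.

Step 5
Reactants: 6 (2E,4S)-4-[(4-methoxyphenyl)methoxy]-3-methylhepta-2,6-dien-1-ol
Product: 7 [(2R,3R)-3-{(1S)-1-[(4-methoxyphenyl)methoxy]but-3-en-1-yl}-3-methyloxiran-2-yl]methanol
Conditions: Ti(OiPr)4 (10 mol%), D-(−)-diethyl tartrate (12 mol%), t-BuOOH, 4 Å MS, CH2Cl2, −20 °C
Reagents that add atoms: tert-butyl hydroperoxide, CC(C)(C)OO
Why: Katsuki–Sharpless asymmetric epoxidation of the trisubstituted E-allylic alcohol; D-(−)-tartrate gives the (2R,3R)-epoxide (mirror image of the L-(+)-tartrate/geraniol case), setting C4 and C5 under reagent control while the terminal vinyl group is not touched.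

Step 6
Reactants: 7 [(2R,3R)-3-{(1S)-1-[(4-methoxyphenyl)methoxy]but-3-en-1-yl}-3-methyloxiran-2-yl]methanol
Product: 8 (2S,3R)-3-{(1S)-1-[(4-methoxyphenyl)methoxy]but-3-en-1-yl}-3-methyloxirane-2-carbaldehyde
Conditions: Dess–Martin periodinane, pyridine, CH2Cl2, 0 °C to rt; used crude
Reagents that add atoms: none
Why: Buffered Dess–Martin oxidation gives the epoxy aldehyde without epoxide opening; the C5 descriptor changes only because CHO outranks the ring carbon.

Step 7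
Reactants: 9 (4S)-4-benzyl-3-propanoyl-1,3-oxazolidin-2-one; 10 tert-butyl bromoacetate
Product: 11 tert-butyl (3R)-4-[(4S)-4-benzyl-2-oxo-1,3-oxazolidin-3-yl]-3-methyl-4-oxobutanoate
Conditions: NaN(SiMe3)2, THF, −78 °C; then 10, −78 to −40 °C
Reagents that add atoms: none
Why: Evans alkylation of the chelated Z-enolate on the face opposite the benzyl group sets C11 as R.

Step 8
Reactants: 11 tert-butyl (3R)-4-[(4S)-4-benzyl-2-oxo-1,3-oxazolidin-3-yl]-3-methyl-4-oxobutanoate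
Product: 12 (2R)-4-tert-butoxy-2-methyl-4-oxobutanoic acid
Conditions: LiOH, H2O2, THF/H2O, 0 °C; Na2SO3; then 1 M HCl to pH 2
Reagents that add atoms: hydrogen peroxide (as LiOOH), OO
Why: Hydroperoxide attacks the exocyclic imide carbonyl selectively and does not epimerise the α-centre or cleave the tert-butyl ester.

Step 9
Reactants: 12 (2R)-4-tert-butoxy-2-methyl-4-oxobutanoic acid
Product: 13 4-tert-butyl 1-methyl (2R)-2-methylbutanedioate
Conditions: MeI, K2CO3, DMF, rt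
Reagents that add atoms: iodomethane, CI
Why: Carboxylate O-alkylation places the future lactone carbonyl (C12) as a methyl ester under conditions too mild to epimerise C11.

Step 10
Reactants: 13 4-tert-butyl 1-methyl (2R)-2-methylbutanedioate
Product: 14 (3R)-4-methoxy-3-methyl-4-oxobutanoic acid
Conditions: CF3CO2H, CH2Cl2, 0 °C to rt
Reagents that add atoms: none
Why: Acidolysis removes only the tert-butyl ester and frees the carboxyl that becomes C8.

Step 11
Reactants: 14 (3R)-4-methoxy-3-methyl-4-oxobutanoic acid; 15 (4S)-4-benzyl-1,3-oxazolidin-2-one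
Product: 17 methyl (2R)-4-[(4S)-4-benzyl-2-oxo-1,3-oxazolidin-3-yl]-2-methyl-4-oxobutanoate, via mixed pivalic anhydride 16 (not isolated)
Conditions: pivaloyl chloride, Et3N, THF, −20 °C; then LiCl, 15, −20 °C to rt
Reagents that add atoms: none
Why: N-acylation through the mixed anhydride occurs at the unhindered acyl carbon and puts the auxiliary on the CH2–CO terminus needed for the aldol.

Step 12
Reactants: 17 methyl (2R)-4-[(4S)-4-benzyl-2-oxo-1,3-oxazolidin-3-yl]-2-methyl-4-oxobutanoate; 8 (2S,3R)-3-{(1S)-1-[(4-methoxyphenyl)methoxy]but-3-en-1-yl}-3-methyloxirane-2-carbaldehyde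
Product: 19 (4S)-4-benzyl-3-{(2S,3S,4R)-2-[(2R,3R)-3-{(1S)-1-[(4-methoxyphenyl)methoxy]but-3-en-1-yl}-3-methyloxiran-2-yl]-4-methyl-5-oxooxolane-3-carbonyl}-1,3-oxazolidin-2-one, via syn-aldol adduct 18 (not isolated)
Conditions: Bu2BOTf, iPr2NEt, CH2Cl2, 0 °C; 8, −78 to 0 °C; pH 7 buffer, MeOH, 30% H2O2; crude adduct, PPTS (10 mol%), CH2Cl2, rt
Reagents that add atoms: none
Why: Intermolecular Evans syn-aldol of the Z-boron enolate (imide enolised in preference to the ester) through a Zimmerman–Traxler chair, with the (S)-benzyl auxiliary fixing C7 and C6 (6S, syn to the C11 side chain) over the weak bias of the epoxy aldehyde; the γ-hydroxy methyl ester then closes to the trans-4,5-disubstituted lactone with the C11 methyl cis to C8.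

Step 13
Reactants: 19 (4S)-4-benzyl-3-{(2S,3S,4R)-2-[(2R,3R)-3-{(1S)-1-[(4-methoxyphenyl)methoxy]but-3-en-1-yl}-3-methyloxiran-2-yl]-4-methyl-5-oxooxolane-3-carbonyl}-1,3-oxazolidin-2-one
Product: 20 (3R,4R,5S)-4-(hydroxymethyl)-5-[(2R,3R)-3-{(1S)-1-[(4-methoxyphenyl)methoxy]but-3-en-1-yl}-3-methyloxiran-2-yl]-3-methyloxolan-2-one
Conditions: NaBH4, THF/H2O (3:1), 0 °C to rt
Reagents that add atoms: none
Why: Borohydride in wet THF reduces the activated N-acyl oxazolidinone to the primary alcohol much faster than the γ-lactone and does not open the epoxide; no stereocentre is touched.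

Step 14
Reactants: 20 (3R,4R,5S)-4-(hydroxymethyl)-5-[(2R,3R)-3-{(1S)-1-[(4-methoxyphenyl)methoxy]but-3-en-1-yl}-3-methyloxiran-2-yl]-3-methyloxolan-2-one
Product: 21 (2S,3S,4R)-2-[(2R,3R)-3-{(1S)-1-[(4-methoxyphenyl)methoxy]but-3-en-1-yl}-3-methyloxiran-2-yl]-4-methyl-5-oxooxolane-3-carbaldehyde
Conditions: Dess–Martin periodinane, pyridine, CH2Cl2, 0 °C; used at once
Reagents that add atoms: none
Why: Neutral Dess–Martin oxidation gives the C8 aldehyde without epimerising C7; β-elimination of the ring oxygen is stereoelectronically disfavoured.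

Step 15
Reactants: 21 (2S,3S,4R)-2-[(2R,3R)-3-{(1S)-1-[(4-methoxyphenyl)methoxy]but-3-en-1-yl}-3-methyloxiran-2-yl]-4-methyl-5-oxooxolane-3-carbaldehyde
Product: 22 (3R,4R,5S)-4-[(1R)-1-hydroxy-3-methylbut-3-en-1-yl]-5-[(2R,3R)-3-{(1S)-1-[(4-methoxyphenyl)methoxy]but-3-en-1-yl}-3-methyloxiran-2-yl]-3-methyloxolan-2-one
Conditions: (+)-Ipc2BOMe (from (−)-α-pinene), CH2=C(CH3)CH2MgCl (0.95 equiv), Et2O, −78 °C to rt, Mg salts filtered off; 21, −78 °C; NaBO3·4H2O, THF/pH 7 buffer, rt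
Reagents that add atoms: 2-methylallylmagnesium chloride, CC(=C)C[Mg]Cl
Why: Brown methallylboration under reagent control (the pinene series opposite to step 2) delivers the methallyl group to the aldehyde face that gives the (8R)-carbinol, at −78 °C and without base so that C7, the lactone and the epoxide are unaffected.

Step 16
Reactants: 22 (3R,4R,5S)-4-[(1R)-1-hydroxy-3-methylbut-3-en-1-yl]-5-[(2R,3R)-3-{(1S)-1-[(4-methoxyphenyl)methoxy]but-3-en-1-yl}-3-methyloxiran-2-yl]-3-methyloxolan-2-one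
Product: 23 (1R)-1-{(2S,3R,4R)-2-[(2R,3R)-3-{(1S)-1-[(4-methoxyphenyl)methoxy]but-3-en-1-yl}-3-methyloxiran-2-yl]-4-methyl-5-oxooxolan-3-yl}-3-methylbut-3-en-1-yl (2E)-2-methylbut-2-enoate
Conditions: tiglic acid, 2,4,6-trichlorobenzoyl chloride, Et3N, THF, rt; then 22, DMAP, PhMe, rt
Reagents that add atoms: tiglic acid, C/C=C(\C)C(=O)O
Why: Yamaguchi esterification acylates the hindered secondary C8–OH with retention and avoids the ketene-mediated deconjugation seen with the acid chloride and amine base.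

Step 17
Reactants: 23 (1R)-1-{(2S,3R,4R)-2-[(2R,3R)-3-{(1S)-1-[(4-methoxyphenyl)methoxy]but-3-en-1-yl}-3-methyloxiran-2-yl]-4-methyl-5-oxooxolan-3-yl}-3-methylbut-3-en-1-yl (2E)-2-methylbut-2-enoate
Product: 24 (1(10)Z,3S,4R,5R,6S,7R,8R,11R)-4,5-epoxy-3-[(4-methoxyphenyl)methoxy]-8-[(2E)-2-methylbut-2-enoyloxy]germacr-1(10)-en-12,6-olide
Conditions: RuCl2(=CHPh)(PCy3)(H2IMes) (second-generation Grubbs catalyst, 15 mol% in portions), 1,4-benzoquinone (10 mol%), PhMe (0.5 mM), 80 °C, Ar sparge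
Reagents that add atoms: none
Why: Ring-closing metathesis between the vinyl and isopropenyl groups, pre-organised by the trans-lactone and trans-epoxide, closes the ten-membered ring; the cis (Z) trisubstituted olefin is the geometry a ring of this size favours, and the electron-poor tiglate olefin does not take part.

Step 18
Reactants: 24 (1(10)Z,3S,4R,5R,6S,7R,8R,11R)-4,5-epoxy-3-[(4-methoxyphenyl)methoxy]-8-[(2E)-2-methylbut-2-enoyloxy]germacr-1(10)-en-12,6-olide
Product: 25 (1(10)Z,3S,4R,5R,6S,7R,8R,11R)-4,5-epoxy-3-hydroxy-8-[(2E)-2-methylbut-2-enoyloxy]germacr-1(10)-en-12,6-olide (CNP0265652.4)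
Conditions: DDQ, CH2Cl2/pH 7 phosphate buffer (10:1), 0 °C to rt
Reagents that add atoms: none
Why: Oxidative PMB cleavage at neutral pH frees C3–OH without the acid that would trigger transannular epoxide opening or the base that would cause acyl migration.

**Compound list**

1 | 2-[(tert-butyldimethylsilyl)oxy]acetaldehyde | CC(C)(C)[Si](C)(C)OCC=O | starting material
2 | 2-(triphenyl-λ5-phosphanylidene)propanal | CC(C=O)=P(c1ccccc1)(c1ccccc1)c1ccccc1 | starting material
3 | (2E)-4-[(tert-butyldimethylsilyl)oxy]-2-methylbut-2-enal | CC(C)(C)[Si](C)(C)OC/C=C(C)/C=O | intermediate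
4 | (2E,4S)-1-[(tert-butyldimethylsilyl)oxy]-3-methylhepta-2,6-dien-4-ol | CC(C)(C)[Si](C)(C)OC/C=C(C)/[C@@H](O)CC=C | intermediate
5 | tert-butyl{[(2E,4S)-4-[(4-methoxyphenyl)methoxy]-3-methylhepta-2,6-dien-1-yl]oxy}dimethylsilane | CC(C)(C)[Si](C)(C)OC/C=C(C)/[C@@H](OCc1ccc(OC)cc1)CC=C | intermediate
6 | (2E,4S)-4-[(4-methoxyphenyl)methoxy]-3-methylhepta-2,6-dien-1-ol | OC/C=C(C)/[C@@H](OCc1ccc(OC)cc1)CC=C | intermediate
7 | [(2R,3R)-3-{(1S)-1-[(4-methoxyphenyl)methoxy]but-3-en-1-yl}-3-methyloxiran-2-yl]methanol | OC[C@H]1O[C@]1(C)[C@@H](OCc1ccc(OC)cc1)CC=C | intermediate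
8 | (2S,3R)-3-{(1S)-1-[(4-methoxyphenyl)methoxy]but-3-en-1-yl}-3-methyloxirane-2-carbaldehyde | O=C[C@H]1O[C@]1(C)[C@@H](OCc1ccc(OC)cc1)CC=C | intermediate
9 | (4S)-4-benzyl-3-propanoyl-1,3-oxazolidin-2-one | CCC(=O)N1C(=O)OC[C@@H]1Cc1ccccc1 | starting material
10 | tert-butyl bromoacetate | CC(C)(C)OC(=O)CBr | starting material
11 | tert-butyl (3R)-4-[(4S)-4-benzyl-2-oxo-1,3-oxazolidin-3-yl]-3-methyl-4-oxobutanoate | CC(C)(C)OC(=O)C[C@@H](C)C(=O)N1C(=O)OC[C@@H]1Cc1ccccc1 | intermediate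
12 | (2R)-4-tert-butoxy-2-methyl-4-oxobutanoic acid | CC(C)(C)OC(=O)C[C@@H](C)C(=O)O | intermediate
13 | 4-tert-butyl 1-methyl (2R)-2-methylbutanedioate | CC(C)(C)OC(=O)C[C@@H](C)C(=O)OC | intermediate
14 | (3R)-4-methoxy-3-methyl-4-oxobutanoic acid | OC(=O)C[C@@H](C)C(=O)OC | intermediate
15 | (4S)-4-benzyl-1,3-oxazolidin-2-one | O=C1OC[C@H](Cc2ccccc2)N1 | starting material
16 | (3R)-4-methoxy-3-methyl-4-oxobutanoic 2,2-dimethylpropanoic anhydride | CC(C)(C)C(=O)OC(=O)C[C@@H](C)C(=O)OC | intermediate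
17 | methyl (2R)-4-[(4S)-4-benzyl-2-oxo-1,3-oxazolidin-3-yl]-2-methyl-4-oxobutanoate | COC(=O)[C@H](C)CC(=O)N1C(=O)OC[C@@H]1Cc1ccccc1 | intermediate
18 | methyl (2R,3S,4S)-3-[(4S)-4-benzyl-2-oxo-1,3-oxazolidine-3-carbonyl]-4-hydroxy-4-[(2R,3R)-3-{(1S)-1-[(4-methoxyphenyl)methoxy]but-3-en-1-yl}-3-methyloxiran-2-yl]-2-methylbutanoate | COC(=O)[C@H](C)[C@H](C(=O)N1C(=O)OC[C@@H]1Cc1ccccc1)[C@H](O)[C@H]1O[C@]1(C)[C@@H](OCc1ccc(OC)cc1)CC=C | intermediate
19 | (4S)-4-benzyl-3-{(2S,3S,4R)-2-[(2R,3R)-3-{(1S)-1-[(4-methoxyphenyl)methoxy]but-3-en-1-yl}-3-methyloxiran-2-yl]-4-methyl-5-oxooxolane-3-carbonyl}-1,3-oxazolidin-2-one | O=C(N1C(=O)OC[C@@H]1Cc1ccccc1)[C@H]1[C@@H](C)C(=O)O[C@@H]1[C@H]1O[C@]1(C)[C@@H](OCc1ccc(OC)cc1)CC=C | intermediate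
20 | (3R,4R,5S)-4-(hydroxymethyl)-5-[(2R,3R)-3-{(1S)-1-[(4-methoxyphenyl)methoxy]but-3-en-1-yl}-3-methyloxiran-2-yl]-3-methyloxolan-2-one | OC[C@H]1[C@@H](C)C(=O)O[C@@H]1[C@H]1O[C@]1(C)[C@@H](OCc1ccc(OC)cc1)CC=C | intermediate
21 | (2S,3S,4R)-2-[(2R,3R)-3-{(1S)-1-[(4-methoxyphenyl)methoxy]but-3-en-1-yl}-3-methyloxiran-2-yl]-4-methyl-5-oxooxolane-3-carbaldehyde | O=C[C@H]1[C@@H](C)C(=O)O[C@@H]1[C@H]1O[C@]1(C)[C@@H](OCc1ccc(OC)cc1)CC=C | intermediate
22 | (3R,4R,5S)-4-[(1R)-1-hydroxy-3-methylbut-3-en-1-yl]-5-[(2R,3R)-3-{(1S)-1-[(4-methoxyphenyl)methoxy]but-3-en-1-yl}-3-methyloxiran-2-yl]-3-methyloxolan-2-one | C=C(C)C[C@@H](O)[C@H]1[C@@H](C)C(=O)O[C@@H]1[C@H]1O[C@]1(C)[C@@H](OCc1ccc(OC)cc1)CC=C | intermediate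
23 | (1R)-1-{(2S,3R,4R)-2-[(2R,3R)-3-{(1S)-1-[(4-methoxyphenyl)methoxy]but-3-en-1-yl}-3-methyloxiran-2-yl]-4-methyl-5-oxooxolan-3-yl}-3-methylbut-3-en-1-yl (2E)-2-methylbut-2-enoate | C=C(C)C[C@@H](OC(=O)/C(C)=C/C)[C@H]1[C@@H](C)C(=O)O[C@@H]1[C@H]1O[C@]1(C)[C@@H](OCc1ccc(OC)cc1)CC=C | intermediate
24 | (1(10)Z,3S,4R,5R,6S,7R,8R,11R)-4,5-epoxy-3-[(4-methoxyphenyl)methoxy]-8-[(2E)-2-methylbut-2-enoyloxy]germacr-1(10)-en-12,6-olide | C/C=C(\C)C(=O)O[C@@H]1C/C(C)=C\C[C@H](OCc3ccc(OC)cc3)[C@@]2(C)O[C@@H]2[C@H]2OC(=O)[C@H](C)[C@@H]21 | intermediate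
25 | (1(10)Z,3S,4R,5R,6S,7R,8R,11R)-4,5-epoxy-3-hydroxy-8-[(2E)-2-methylbut-2-enoyloxy]germacr-1(10)-en-12,6-olide (CNP0265652.4) | C/C=C(\C)C(=O)O[C@@H]1C/C(C)=C\C[C@H](O)[C@@]2(C)O[C@@H]2[C@H]2OC(=O)[C@H](C)[C@@H]21 | target

**Step count and risks**

Total steps: 18. Longest linear sequence: 13 (steps 1–6, then 12–18).

Steps most likely to fail:

1. Step 17 (closure of a strained ten-membered ring to a trisubstituted olefin; oligomerisation or no turnover). The fallback replaces metathesis by a Nozaki–Hiyama–Kishi macrocyclisation followed by a reductive allylic transposition. It sets out from aldehyde 21 and comes back at 24. Aldehyde 21 is treated with B-(2-bromoallyl)diisopinocampheylborane (made from allene and Ipc2BBr of the (−)-α-pinene series; same facial sense as step 15) to give the (8R)-2-bromoallyl carbinol F1. F1 is esterified as in step 16 to the tiglate F2. The terminal vinyl group of F2 is cleaved (OsO4 cat., N-methylmorpholine N-oxide; then NaIO4) to the C1 aldehyde F3; the bromoalkene and the tiglate react far more slowly. F3 is cyclised with CrCl2 and NiCl2 (cat.) in DMSO at high dilution to the ten-membered allylic alcohol with an exocyclic methylene F4 (C1 epimers, both usable). F4 is treated with 2-nitrobenzenesulfonylhydrazide, PPh3 and diethyl azodicarboxylate (THF, −30 °C to rt); the allylic diazene loses N2 with hydrogen delivery to the exocyclic CH2, which creates the C10 methyl and the endocyclic 1(10) olefin of 24. The olefin geometry from this step is set by the ring and has to be confirmed by NOE.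

2. Step 12 (a sensitive α,β-epoxy aldehyde under Lewis-acidic boron conditions; possible stereochemical mismatch). The fallback reverses the order of aldol and epoxidation so that the epoxide is set by substrate direction. It sets out from allylic alcohol 6 and comes back at 18, which is lactonised to 19 as in step 12. Alcohol 6 is oxidised with MnO2 (CH2Cl2) to the dienal F5. The same boron aldol of 17 with F5 gives the syn-aldol allylic alcohol F6, which is worked up cold and used at once so that it does not lactonise. mCPBA (NaHCO3, CH2Cl2, 0 °C) then epoxidises the C4=C5 olefin under direction by the free C6–OH; the methyl group cis to the carbinol carbon enforces the H-eclipsed conformer (A(1,3) strain), which gives the threo epoxy alcohol 18.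

3. Step 15 (diastereoselectivity of the methallylation next to the C7 stereocentre). The fallback sets C8 by ketone reduction instead of by allylboration. It sets out from aldehyde 21 and comes back at 22. A Barbier addition (CH2=C(CH3)CH2Br, Zn, THF/aqueous NH4Cl) gives the carbinol as a mixture of C8 epimers F7. Dess–Martin oxidation converts the mixture into the single β,γ-unsaturated ketone F8. Corey–Bakshi–Shibata reduction with (S)-2-methyl-CBS-oxazaborolidine and catecholborane (PhMe, −78 °C; ring carbon as the large group, CH2 as the small group) gives the (8R)-alcohol 22 without hydroborating the olefins.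

**Further compounds**

F1 | step 17 | (3R,4R,5S)-4-[(1R)-3-bromo-1-hydroxybut-3-en-1-yl]-5-[(2R,3R)-3-{(1S)-1-[(4-methoxyphenyl)methoxy]but-3-en-1-yl}-3-methyloxiran-2-yl]-3-methyloxolan-2-one | C=C(Br)C[C@@H](O)[C@H]1[C@@H](C)C(=O)O[C@@H]1[C@H]1O[C@]1(C)[C@@H](OCc1ccc(OC)cc1)CC=C
F2 | step 17 | (1R)-3-bromo-1-{(2S,3R,4R)-2-[(2R,3R)-3-{(1S)-1-[(4-methoxyphenyl)methoxy]but-3-en-1-yl}-3-methyloxiran-2-yl]-4-methyl-5-oxooxolan-3-yl}but-3-en-1-yl (2E)-2-methylbut-2-enoate | C=C(Br)C[C@@H](OC(=O)/C(C)=C/C)[C@H]1[C@@H](C)C(=O)O[C@@H]1[C@H]1O[C@]1(C)[C@@H](OCc1ccc(OC)cc1)CC=C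
F3 | step 17 | (1R)-3-bromo-1-{(2S,3R,4R)-2-[(2R,3R)-3-{(1S)-1-[(4-methoxyphenyl)methoxy]-3-oxopropyl}-3-methyloxiran-2-yl]-4-methyl-5-oxooxolan-3-yl}but-3-en-1-yl (2E)-2-methylbut-2-enoate | C=C(Br)C[C@@H](OC(=O)/C(C)=C/C)[C@H]1[C@@H](C)C(=O)O[C@@H]1[C@H]1O[C@]1(C)[C@@H](OCc1ccc(OC)cc1)CC=O
F4 | step 17 | (3S,4R,5R,6S,7R,8R,11R)-4,5-epoxy-1-hydroxy-3-[(4-methoxyphenyl)methoxy]-8-[(2E)-2-methylbut-2-enoyloxy]germacr-10(14)-en-12,6-olide (C1 epimers) | C/C=C(\C)C(=O)O[C@@H]1CC(=C)C(O)C[C@H](OCc3ccc(OC)cc3)[C@@]2(C)O[C@@H]2[C@H]2OC(=O)[C@H](C)[C@@H]21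
F5 | step 12 | (2E,4S)-4-[(4-methoxyphenyl)methoxy]-3-methylhepta-2,6-dienal | O=C/C=C(C)/[C@@H](OCc1ccc(OC)cc1)CC=C
F6 | step 12 | methyl (2R,3S,4R,5E,7S)-3-[(4S)-4-benzyl-2-oxo-1,3-oxazolidine-3-carbonyl]-4-hydroxy-7-[(4-methoxyphenyl)methoxy]-2,6-dimethyldeca-5,9-dienoate | COC(=O)[C@H](C)[C@H](C(=O)N1C(=O)OC[C@@H]1Cc1ccccc1)[C@H](O)/C=C(C)/[C@@H](OCc1ccc(OC)cc1)CC=C
F7 | step 15 | (3R,5S)-4-(1-hydroxy-3-methylbut-3-en-1-yl)-5-[(2R,3R)-3-{(1S)-1-[(4-methoxyphenyl)methoxy]but-3-en-1-yl}-3-methyloxiran-2-yl]-3-methyloxolan-2-one (22 plus its C8 epimer; ring C4 configured as in 22) | C=C(C)CC(O)[C@H]1[C@@H](C)C(=O)O[C@@H]1[C@H]1O[C@]1(C)[C@@H](OCc1ccc(OC)cc1)CC=C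
F8 | step 15 | (3R,4S,5S)-5-[(2R,3R)-3-{(1S)-1-[(4-methoxyphenyl)methoxy]but-3-en-1-yl}-3-methyloxiran-2-yl]-3-methyl-4-(3-methylbut-3-enoyl)oxolan-2-one | C=C(C)CC(=O)[C@H]1[C@@H](C)C(=O)O[C@@H]1[C@H]1O[C@]1(C)[C@@H](OCc1ccc(OC)cc1)CC=C
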